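**Retrosynthetic overview**

1. The target is cut first at a phenolic acetate that masks the ferulate OH, then in a single retro-step at both C4–C4a and O1–C2 of the 2H-pyran ring (ring B). This gives acetovanillone (ring A with all its substituents) and a C5 enal that already carries the O-acetylferulate ester.
2. Enabling feature: O1–C8a–C4a of ring B is a phenol oxygen with its only free ortho carbon (the other ortho carbon, C8, bears OMe), and C4=C3–C2 is the carbon chain of an enal. Ring B is therefore the closed form of the 1-oxatriene O1=C8a–C4a=C4–C3=C2, a vinyl o-quinone methide.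
3. Forward, a boronic acid-templated ortho-hydroxyalkylation makes C4–C4a through a temporary 1,3,2-dioxaborin ring. A chiral Brønsted acid opens that ring to the oxatriene, whose oxa-6π closure makes O1–C2 and the quaternary stereocentre C2.
4. The enal comes from isoprene monoepoxide by SN2′ chloride opening, Steglich esterification with O-acetylferulic acid and N-oxide oxidation of the allylic chloride.
5. Ring order: both benzene rings are bought; the dioxaborin ring forms and is expelled within the key step; ring B is the only ring the synthesis builds.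

Key step: step 5

Assumption: which enantiomer of the chiral acid in step 5 (and which lipase in the fallback to step 5) leads to the (R)-chromene cannot be derived from first principles and is fixed by a first experiment; the (R)-acid is written, and its mirror image is used if the sense is opposite.

**Route**

Step 1
Reactants: 1 2-methyl-2-vinyloxirane (isoprene monoepoxide, racemic)
Product: 2 (E)-4-chloro-2-methylbut-2-en-1-ol
Conditions: TiCl4, CH2Cl2, −90 to −80 °C; aq. HCl quench
Reagents that add atoms: titanium tetrachloride, Cl[Ti](Cl)(Cl)Cl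
Why: Lewis acid-mediated SN2′ (1,4-) opening of a vinyl epoxide, in which TiCl4 activates the oxirane oxygen and delivers chloride to the vinyl terminus, should give the primary allylic chloride with the (E)-trisubstituted alkene because the allyl cation-like transition state keeps the titanium-bound CH2O arm trans to the new CH2Cl group.

Step 2
Reactants: 3 (E)-ferulic acid
Product: 4 (E)-3-(4-acetoxy-3-methoxyphenyl)prop-2-enoic acid (O-acetylferulic acid)
Conditions: Ac2O, pyridine, 0 °C to rt; then H2O
Reagents that add atoms: acetic anhydride, CC(=O)OC(C)=O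
Why: Phenol O-acetylation with an anhydride under nucleophilic base catalysis, the mixed anhydride formed at the carboxyl group being hydrolysed back to the acid on aqueous work-up so that only the phenol stays acylated.

Step 3
Reactants: 2 (E)-4-chloro-2-methylbut-2-en-1-ol; 4 (E)-3-(4-acetoxy-3-methoxyphenyl)prop-2-enoic acid
Product: 5 (E)-4-chloro-2-methylbut-2-en-1-yl (E)-3-(4-acetoxy-3-methoxyphenyl)prop-2-enoate
Conditions: DCC, DMAP (cat.), CH2Cl2, 0 °C to rt
Reagents that add atoms: none
Why: Steglich esterification, in which the acylpyridinium form of 4 acylates the unhindered primary allylic alcohol of 2 under neutral conditions that should leave the allylic chloride, the aryl acetate and both (E)-alkenes untouched.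

Step 4
Reactants: 5 (E)-4-chloro-2-methylbut-2-en-1-yl (E)-3-(4-acetoxy-3-methoxyphenyl)prop-2-enoate
Product: 6 (E)-2-methyl-4-oxobut-2-en-1-yl (E)-3-(4-acetoxy-3-methoxyphenyl)prop-2-enoate
Conditions: N-methylmorpholine N-oxide (4 equiv), NaI (cat.), 4 Å MS, MeCN, rt
Reagents that add atoms: N-methylmorpholine N-oxide, C[N+]1([O-])CCOCC1
Why: N-oxide (Kornblum-type) oxidation of an activated halide, in which iodide-assisted SN2 displacement of the primary allylic chloride by the N-oxide oxygen and base-induced N–O cleavage of the alkoxyammonium salt should give the enal without over-oxidation, conjugation holding the (E)-geometry.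

Step 5
Reactants: 6 (E)-2-methyl-4-oxobut-2-en-1-yl (E)-3-(4-acetoxy-3-methoxyphenyl)prop-2-enoate; 7 acetovanillone, 1-(4-hydroxy-3-methoxyphenyl)ethan-1-one
Product: 10 [(2R)-6-acetyl-8-methoxy-2-methyl-2H-chromen-2-yl]methyl (E)-3-(4-acetoxy-3-methoxyphenyl)prop-2-enoate, via benzodioxaborin 8 (not isolated), via vinyl o-quinone methide 9 (not isolated)
Conditions: PhB(OH)2 (1.0 equiv), (R)-3,3′-bis(2,4,6-triisopropylphenyl)-1,1′-binaphthyl-2,2′-diyl N-triflylphosphoramide (10 mol %), 5 Å MS, PhMe, 50 °C
Reagents that add atoms: none
Why: Proposed new method: PhB(OH)2 esterifies the phenolic oxygen of 7 and hands the aldehyde carbon of 6 to the ortho carbon through a six-membered boron chelate (boronic acid-templated ortho-hydroxyalkylation), which forms the C4–C4a bond and closes the temporary 1,3,2-dioxaborin ring of 8 in a boron-templated six-membered transition state. The chiral N-triflylphosphoramide then ionises the benzylic, allylic C4–O bond of 8 at a temperature below that of the uncatalysed thermal cycloreversion, so that the vinyl o-quinone methide 9 is born as a hydrogen-bonded contact ion pair with the chiral anion while the boron leaves as phenylboron oxide and is recovered as PhB(OH)2 on work-up. The 1-oxatriene O1=C8a–C4a=C4–C3=C2 of 9 closes ring B by a thermal disrotatory oxa-6π electrocyclisation (in the ion-pair picture a 6-endo collapse of the hydroxyallyl cation), which forms the O1–C2 bond. The only new stereocentre, the quaternary C2, should be fixed by the helical sense in which the cisoid oxatriene coils inside the chiral pocket, the anion being anchored at O1 next to the 8-OMe group while the defined (E)-geometry of 6 places CH3 inward and the CH2O-acyl arm outward. The selectivities needed are ortho-regiocontrol, secured because the second ortho position of the phenol is blocked by OMe, and chemoselectivity, secured because the acetylated ferulate ring of 6 carries no free phenol that could enter the same manifold. Closest known reaction types: the racemic PhB(OH)2/carboxylic acid chromenylation of phenols with enals, and the chiral N-triflylphosphoramide-catalysed intramolecular allylic substitution of o-hydroxyaryl allylic alcohols to 2H-chromenes through chiral contact ion pairs.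

Step 6
Reactants: 10 [(2R)-6-acetyl-8-methoxy-2-methyl-2H-chromen-2-yl]methyl (E)-3-(4-acetoxy-3-methoxyphenyl)prop-2-enoate
Product: 11 [(2R)-6-acetyl-8-methoxy-2-methyl-2H-chromen-2-yl]methyl (E)-3-(4-hydroxy-3-methoxyphenyl)prop-2-enoate (CNP0168033.1)
Conditions: pyrrolidine (2 equiv), CH2Cl2, 0 °C, exclusion of UV light
Reagents that add atoms: none
Why: Chemoselective aminolysis of an aryl ester, in which phenoxide is a far better leaving group than the hindered neopentyl-type alkoxide of the ferulate ester, so that pyrrolidine should remove only the phenolic acetate while C2 is not involved and keeps its (R)-configuration.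

**Compound list**

1 | 2-methyl-2-vinyloxirane (isoprene monoepoxide, racemic) | CC1(C=C)CO1 | starting material
2 | (E)-4-chloro-2-methylbut-2-en-1-ol | OC/C(C)=C/CCl | intermediate
3 | (E)-ferulic acid, (E)-3-(4-hydroxy-3-methoxyphenyl)prop-2-enoic acid | COc1cc(/C=C/C(=O)O)ccc1O | starting material
4 | (E)-3-(4-acetoxy-3-methoxyphenyl)prop-2-enoic acid | COc1cc(/C=C/C(=O)O)ccc1OC(C)=O | intermediate
5 | (E)-4-chloro-2-methylbut-2-en-1-yl (E)-3-(4-acetoxy-3-methoxyphenyl)prop-2-enoate | COc1cc(/C=C/C(=O)OC/C(C)=C/CCl)ccc1OC(C)=O | intermediate
6 | (E)-2-methyl-4-oxobut-2-en-1-yl (E)-3-(4-acetoxy-3-methoxyphenyl)prop-2-enoate | COc1cc(/C=C/C(=O)OC/C(C)=C/C=O)ccc1OC(C)=O | intermediate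
7 | acetovanillone, 1-(4-hydroxy-3-methoxyphenyl)ethan-1-one | CC(=O)c1ccc(O)c(OC)c1 | starting material
8 | (E)-3-(6-acetyl-8-methoxy-2-phenyl-4H-1,3,2-benzodioxaborin-4-yl)-2-methylprop-2-en-1-yl (E)-3-(4-acetoxy-3-methoxyphenyl)prop-2-enoate (either configuration at C4 of the dioxaborin, lost on ionisation) | CC(=O)c1cc(OC)c2OB(c3ccccc3)OC(/C=C(\C)COC(=O)/C=C/c3ccc(OC(C)=O)c(OC)c3)c2c1 | intermediate
9 | (E)-4-[(1Z)-3-acetyl-5-methoxy-6-oxocyclohexa-2,4-dien-1-ylidene]-2-methylbut-2-en-1-yl (E)-3-(4-acetoxy-3-methoxyphenyl)prop-2-enoate (vinyl o-quinone methide, hydrogen-bonded to the chiral acid) | CC(=O)C1=C/C(=C/C=C(\C)COC(=O)/C=C/c2ccc(OC(C)=O)c(OC)c2)C(=O)C(OC)=C1 | intermediate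
10 | [(2R)-6-acetyl-8-methoxy-2-methyl-2H-chromen-2-yl]methyl (E)-3-(4-acetoxy-3-methoxyphenyl)prop-2-enoate | COc1cc(/C=C/C(=O)OC[C@@]2(C)C=Cc3cc(C(C)=O)cc(OC)c3O2)ccc1OC(C)=O | intermediate
11 | [(2R)-6-acetyl-8-methoxy-2-methyl-2H-chromen-2-yl]methyl (E)-3-(4-hydroxy-3-methoxyphenyl)prop-2-enoate | COc1cc(/C=C/C(=O)OC[C@@]2(C)C=Cc3cc(C(C)=O)cc(OC)c3O2)ccc1O | target

**Count and risks**

Total step count: 6
Longest linear sequence: 5 steps (steps 1, 3, 4, 5, 6 from isoprene monoepoxide; equally steps 2, 3, 4, 5, 6 from ferulic acid)

Steps most likely to fail: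

1. Step 5. The chiral ion pair may fail to steer the ring closure, either because catalyst-free thermal cycloreversion of the dioxaborin lets the oxatriene close outside the chiral pocket, or because the pocket discriminates too weakly between CH3 and the CH2O-acyl arm. The ortho-hydroxyalkylation of the deactivated phenol may also stall at 50 °C. Fallback (known chemistry; the ring closure is run racemic and the stereocentre is then set by a lipase, a serine hydrolase): it sets out from 2 and comes back at 10. Acetylation of 2 (Ac2O, pyridine) gives (E)-4-chloro-2-methylbut-2-en-1-yl acetate F1. N-oxide oxidation as in step 4 gives (E)-2-methyl-4-oxobut-2-en-1-yl acetate F2. Chromenylation of 7 with F2 (PhB(OH)2, EtCO2H, PhMe, reflux, water separator) gives racemic (6-acetyl-8-methoxy-2-methyl-2H-chromen-2-yl)methyl acetate F3. Enantioselective hydrolysis with a lipase chosen by screening (for example immobilised Candida antarctica lipase B, phosphate buffer pH 7/MTBE, 30 °C, stopped near half conversion) should give [(2R)-6-acetyl-8-methoxy-2-methyl-2H-chromen-2-yl]methanol F4 beside unreacted [(2S)-6-acetyl-8-methoxy-2-methyl-2H-chromen-2-yl]methyl acetate F5, which are separated by chromatography. Steglich esterification of F4 with 4 (DCC, DMAP, CH2Cl2) gives 10.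

2. Step 4. The (E)-geometry may be lost through dienol formation under the basic N-oxide, the N-oxide may attack the aryl acetate, or displacement of the allylic chloride may be sluggish. Fallback (the aldehyde is carried as an acetal instead of being made by oxidation in the presence of the ester): it sets out from 4 and comes back at 6. Commercial 3-methylbut-2-enal diethyl acetal is oxidised at its (E)-methyl group (SeO2 cat., t-BuOOH, CH2Cl2; then NaBH4 to return over-oxidised aldehyde) to (E)-4,4-diethoxy-2-methylbut-2-en-1-ol F6. Steglich esterification of F6 with 4 gives (E)-4,4-diethoxy-2-methylbut-2-en-1-yl (E)-3-(4-acetoxy-3-methoxyphenyl)prop-2-enoate F7. Mild acetal hydrolysis (oxalic acid, wet silica gel, CH2Cl2, rt) gives 6.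

3. Step 6. Aminolysis of the alkyl ferulate ester or aza-Michael addition of the amine to the cinnamate may compete with removal of the phenolic acetate. Fallback (the ferulate is rebuilt without any phenol protection): it sets out from 10 and comes back at 11. Complete methanolysis of 10 (K2CO3, MeOH, rt) gives [(2R)-6-acetyl-8-methoxy-2-methyl-2H-chromen-2-yl]methanol F4. Acylation with Meldrum's acid (PhMe, 100 °C) gives 3-{[(2R)-6-acetyl-8-methoxy-2-methyl-2H-chromen-2-yl]methoxy}-3-oxopropanoic acid F8. Knoevenagel–Doebner condensation of F8 with vanillin (pyridine, piperidine cat., 60 °C) gives 11 directly with the free phenol and the (E)-alkene.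

**Further compounds**

F1 | step 5 | (E)-4-chloro-2-methylbut-2-en-1-yl acetate | CC(=O)OC/C(C)=C/CCl
F2 | step 5 | (E)-2-methyl-4-oxobut-2-en-1-yl acetate | CC(=O)OC/C(C)=C/C=O
F3 | step 5 | racemic (6-acetyl-8-methoxy-2-methyl-2H-chromen-2-yl)methyl acetate | CC(=O)OCC1(C)C=Cc2cc(C(C)=O)cc(OC)c2O1
F4 | step 5 | [(2R)-6-acetyl-8-methoxy-2-methyl-2H-chromen-2-yl]methanol | OC[C@@]1(C)C=Cc2cc(C(C)=O)cc(OC)c2O1
F5 | step 5 | [(2S)-6-acetyl-8-methoxy-2-methyl-2H-chromen-2-yl]methyl acetate | CC(=O)OC[C@]1(C)C=Cc2cc(C(C)=O)cc(OC)c2O1
F6 | step 4 | (E)-4,4-diethoxy-2-methylbut-2-en-1-ol | CCOC(OCC)/C=C(\C)CO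
F7 | step 4 | (E)-4,4-diethoxy-2-methylbut-2-en-1-yl (E)-3-(4-acetoxy-3-methoxyphenyl)prop-2-enoate | COc1cc(/C=C/C(=O)OC/C(C)=C/C(OCC)OCC)ccc1OC(C)=O
F8 | step 6 | 3-{[(2R)-6-acetyl-8-methoxy-2-methyl-2H-chromen-2-yl]methoxy}-3-oxopropanoic acid | OC(=O)CC(=O)OC[C@@]1(C)C=Cc2cc(C(C)=O)cc(OC)c2O1
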